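The earlier runs and the new flask are calculated with made-up constants; scatter was added.

| flask | starting material | coupling partner | protic impurity | remark | time |
|---|---|---|---|---|---|
| zeta | 0.15 M | 0.16 M | 0.020 M | run made earlier |  |
| eta | 1.3 M | 0.16 M | 0.020 M | run made earlier |  |
| larch | 0.20 M | 0.160 M | 0.0200 M |  | 50 h |
| ash | 0.40 M | 0.160 M | 0.0200 M |  | 50 h |
| birch | 0.80 M | 0.160 M | 0.0200 M |  | 50 h |
| alder | 1.5 M | 0.160 M | 0.0200 M |  | 50 h |

| run | time / h | target / % |
|---|---|---|
| zeta | 3.00 | 2.8 |
| zeta | 8.00 | 9.1 |
| zeta | 15.0 | 13.7 |
| zeta | 25.0 | 20.4 |
| eta | 2.00 | 3.2 |
| eta | 5.00 | 4.2 |
| eta | 10.0 | 3.6 |
| eta | 25.0 | 3.9 |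

(standard deviation of a reading: 1 percentage point)

- percentages count the starting material that a species holds: one side product B counts as two
- on the list of suspects stand: starting material + coupling partner <-> target; starting material + 2 coupling partner -> side product A; coupling partner + protic impurity -> quenched reagent; starting material + target -> side product B
- "hardly changes" means that all values lie within two and a half points (for a concentration: within two and a half percent of the largest)

- [target] at the end for larch, ash, birch, alder, in this order
- how that number moves from the first to the last of them (falls all the way / falls, then rises / hardly changes / rises all the way / rises, then falls)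

- A small charge of coupling partner, 0.160 M, lies below each charge of starting material in the row, so it is the limiting reagent there.
- On the list of suspects, target is made by one step and consumed by another, and both run in proportion to starting material. Charge times time therefore serves as a clock for target's rise and for its loss.
- Folding the givens into one number gives the dose D, a flask's charge of starting material times its time, divided by the same product for eta at 5.00 h, where eta's target first reads level; for larch at 50 h this is 1.54. D = 1 thus means the exposure that brought eta to its level, read as 0.0507 M.
- The quench step contains no starting material, so it need not keep this clock. Zeta at 25.0 h has D = 0.577 and 0.0306 M of target, while eta at 2.00 h has D = 0.400 and 0.0416 M. Eta holds more at the smaller dose, but the gap lies under eta's scatter of 0.0130 M, so these readings do not reject a single number.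
- At 50 h, D is 1.54 for larch, 3.08 for ash, 6.15 for birch and 11.5 for alder, while eta's readings end at D = 5.00.
- The reckoning here therefore puts larch slightly short of ash, both near eta's level, and expects the row to drop at birch and drop again at alder, whose doses stand past eta's last one: rises, then falls.
- The forecast gives 0.04 M, 0.048 M, 0.05 M and 0.05 M, rises all the way, holding that “Eta's flat tail shows side product B is minor”, and so parts from this reckoning on birch and alder.
- The flasks give 0.0487 M, 0.0593 M, 0.0455 M and 0.0179 M: the row rises, then falls, turning at 0.41 M, which is D = 3.13.

    starting material + coupling partner ⇌ target (K = 82.5 /M, k = 0.0826 /M/h)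
    starting material + 2 coupling partner → side product A (k = 0.201 /M²/h)
    coupling partner + protic impurity → quenched reagent (k = 0.653 /M/h)
    starting material + target → side product B (k = 0.0333 /M/h)

- In larch at 50.0 h, with D = 1.54, target is still made 2.60 times faster than it is used up. Ash at 25.0 h has that same dose and holds 0.0536 M, against 0.0487 M in larch. Birch at 25.0 h has the dose of ash at 50 h, D = 3.08, and holds 0.0613 M, against 0.0593 M in ash.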